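The constants are not given, so a clock for J has to be read off the runs.

| setting | Friday's | Thursday's | Wednesday's | ash | oak | maple | alder |
|---|---|---|---|---|---|---|---|
| X | 0.086 M (in portions, 3) | 0.086 M (in portions, 3) | 0.086 M (in portions, 3) | 0.086 M (in portions, 3) | 0.086 M (in portions, 3) | 0.086 M (in portions, 3) | 0.086 M (in portions, 3) |
| E | 0.37 equiv | 1.5 equiv | 3.4 equiv | 0.500 equiv | 1.00 equiv | 2.00 equiv | 4.00 equiv |
| remark | run made earlier; portions every 10 h | run made earlier; portions every 10 h | run made earlier; portions every 10 h | the portions of X follow each other after 10 h, the first at the start | the portions of X follow each other after 10 h, the first at the start | the portions of X follow each other after 10 h, the first at the start | the portions of X follow each other after 10 h, the first at the start |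
| time |  |  |  | 30 h | 30 h | 30 h | 30 h |

| run | time / h | J / % | G / % |
|---|---|---|---|
| Friday's | 3.00 | 4.3 | 3.4 |
| Friday's | 6.00 | 4.7 | 7.4 |
| Friday's | 10.0 | 7.6 | 10.9 |
| Friday's | 12.0 | 6.4 | 16.4 |
| Friday's | 15.0 | 5.4 | 26.9 |
| Thursday's | 1.33 | 7.7 | 2.3 |
| Thursday's | 4.00 | 11.8 | 8.7 |
| Thursday's | 8.00 | 14.0 | 12.1 |
| Thursday's | 10.0 | 9.8 | 12.4 |
| Thursday's | 15.0 | 16.9 | 34.8 |
| Wednesday's | 3.00 | 15.8 | 5.1 |
| Wednesday's | 6.00 | 13.7 | 7.0 |
| Wednesday's | 10.0 | 8.0 | 9.4 |
| Wednesday's | 12.0 | 19.6 | 15.5 |
| Wednesday's | 15.0 | 16.6 | 19.5 |

(standard deviation of a reading: 1 percentage point)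

- in percentages every species weighs as the X in it: one G counts as two
- "hardly changes" means that all values lie within two and a half points (for a concentration: within two and a half percent of the largest)
- a step back or a flat step of under half a point counts as no turn

1. share of J in all that became J or G or L for ash, oak, maple, alder, in this order
2. the course of these numbers from the first flask to the last (falls, then rises / hardly changes / rises all the way / falls all the way / rises, then falls)

Friday's J is still climbing at 10.0 h, where it reads 7.6%, but Wednesday's falls from 15.8% at 3.00 h to 8.0% at 10.0 h. Those two readings of Wednesday's give J's fading time, an apparent half-life with making and losing taken net: 7.13 h, a reading that carries the scatter of 1 percentage point.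

Turn the question round. A rise all the way asks alder's J to stand above maple's at the asked time, 10.0 h after the last portion, and a fading time long against that interval would suit that. Wednesday's run, the richest so far at 3.4 equiv and next to alder's 4.00 equiv, stands the other way: the interval holds 1.40 fading times. At 10.0 h, when the second portion is due, Thursday's J of 9.8% reads above both Friday's 7.6% and Wednesday's 8.0%, with a gap of 2.2 points at the widest against a scatter of 1 point. Wednesday's 19.6% at 12.0 h, after the second portion, reckoned forward at that fading time to 20.0 h, becomes 9.00%. The reckoning here takes that figure as a stand-in for alder's share at the asked time, an estimate that treats alder's X as turned over by then, and with Thursday's reading above Wednesday's it commits to a row that rises, then falls.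

The forecast gives 6.5%, 10%, 12.5%, 14% and rises all the way, on the ground that “With more E, more X goes down the J route, and E is not exhausted.” It parts from the reckoning here at alder, 14% against 9.00%.

The flask gives 4.68%, 10.3%, 14.5%, 9.80%: rises, then falls.

    E + J → L (k = 0.550 L mol⁻¹ h⁻¹)
    X + J → G (k = 7.90 L mol⁻¹ h⁻¹)
    X + E → J + Q (k = 1.90 L mol⁻¹ h⁻¹)

The row turns at 2.1 equiv. Reckoned over 5.00 h with the fading time of 7.13 h, alder's J of 15.6% at 15.0 h comes to 9.57%, and alder holds 8.10% at 20.0 h.

(All runs are calculated for substances that don't exist; scatter was added.)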